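Feature: C6 and C8 (ring A) and C3' and C5' (ring B), the carbons that bear the four outer methoxyls, are the only C–H carbons of a plain 5,7,4'-trioxygenated flavone that lie ortho or para to the oxygens at C5, C7, O1 and C4'. They are therefore the carbons where that core is halogenated.
Key disconnection: the aryl–oxygen bonds C6–O, C8–O, C3'–O and C5'–O are cut together. This leads back to a tetrabromoflavone and sodium methoxide (copper-catalysed methanolysis).
Earlier disconnections: four C–Br bonds (electrophilic bromination of genkwanin), then the O7–CH3 bond (methylation of the most acidic hydroxyl of apigenin).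
Ring order: no ring is formed; rings A, C and B and all fifteen skeletal carbons are bought with apigenin.
Forward: apigenin 1 → genkwanin 2 → tetrabromide 3; 3 + sodium methoxide 4 → bis-phenoxides 5 and 6 → target 7.

Key step: step 3

Remark: the target has no stereocentre and no axis or plane of chirality. It is achiral, so the SMILES defines it fully and no stereocontrol is required.

Step 1
Reactants: 1 apigenin (5,7,4'-trihydroxyflavone)
Product: 2 genkwanin (5,4'-dihydroxy-7-methoxyflavone)
Conditions: MeI (1.05 equiv), K2CO3 (1.0 equiv), DMF, 0 °C → rt
Reagents that add atoms: methyl iodide, CI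
Why: This is a Williamson ether synthesis under acidity control, in which the 7-OH (para to the C4 carbonyl, hence a vinylogous carboxylic acid) is deprotonated first, the 5-OH is tied up in a hydrogen bond to C4=O, and limiting base and methyl iodide to about one equivalent each should leave the less acidic 4'-OH largely untouched, in line with the established 7-O preference of apigenin towards alkyl halides and carbonate.

Step 2
Reactants: 2 genkwanin
Product: 3 6,8,3',5'-tetrabromo-5,4'-dihydroxy-7-methoxyflavone
Conditions: Br2 (4.2 equiv), AcOH, rt → 50 °C
Reagents that add atoms: bromine, BrBr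
Why: This is a fourfold electrophilic aromatic bromination in which C6 and C8 (ortho/para to the 5-OH, ortho to the 7-OMe) and C3' and C5' (ortho to the 4'-OH) are far more nucleophilic than C3 of the hydrogen-bonded, acid-protonated pyranone, so metering bromine to just over four equivalents should stop the reaction at 3.

Step 3
Reactants: 3 6,8,3',5'-tetrabromo-5,4'-dihydroxy-7-methoxyflavone; 4 sodium methoxide
Product: 7 5,4'-dihydroxy-6,7,8,3',5'-pentamethoxyflavone (target), via tetrabromide disodium salt 5 (not isolated), via target disodium salt 6 (not isolated)
Conditions: 4 (16 equiv, 5.4 M in MeOH), CuBr (0.5 equiv), DMF, 100 °C, Ar; then 2 M HCl, 0 °C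
Reagents that add atoms: sodium methoxide (4), C[O-].[Na+]
Why: Two equivalents of 4 first convert 3 into bis-phenoxide 5, whose charge is delocalised towards C2 and C4=O and so shields the pyranone from methoxide. A copper(I) methoxide species (formally [Cu(OMe)2]−, kept in solution by DMF) then takes up each C–Br bond by oxidative addition and releases the aryl methyl ether by reductive elimination, forming the C6–O, C8–O, C3'–O and C5'–O bonds one after another and ending at 6, which the acid quench protonates to 7. The closest known reaction type is the Ullmann-type copper-catalysed methanolysis of aryl bromides, established both for 2,6-dibromophenols with the hydroxyl left free and for 6,8-dibromo-5-hydroxyflavones, and here both substrate classes sit in one molecule. No ring is closed and no stereocentre is created. Exchange must beat hydrodebromination and diaryl ether formation at all four sites, which a dry, oxygen-free medium, a large excess of concentrated methoxide and enough copper to cover what the 5-oxido-4-keto chelate binds should secure, while C3 carries no halogen and any addition–elimination at C7 merely swaps methoxyl for methoxyl. If methoxide opens ring C reversibly, the freed 2,6-dioxidoaryl ketone is symmetric about its C4a–C7 axis whenever C6 and C8 bear like groups, and the mixed bromo/methoxy stages funnel into the same 6,8-dimethoxy compound, so a Wessely–Moser-type reclosure cannot lead to an isomer of 7.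

Compound list
1 | apigenin (5,7,4'-trihydroxyflavone) | O=c1cc(-c2ccc(O)cc2)oc2cc(O)cc(O)c12 | starting material
2 | genkwanin (5,4'-dihydroxy-7-methoxyflavone) | COc1cc(O)c2c(=O)cc(-c3ccc(O)cc3)oc2c1 | intermediate
3 | 6,8,3',5'-tetrabromo-5,4'-dihydroxy-7-methoxyflavone | COc1c(Br)c(O)c2c(=O)cc(-c3cc(Br)c(O)c(Br)c3)oc2c1Br | intermediate
4 | sodium methoxide | C[O-].[Na+] | starting material
5 | disodium 5,4'-bis-phenoxide of tetrabromide 3 (not isolated) | COc1c(Br)c([O-])c2c(=O)cc(-c3cc(Br)c([O-])c(Br)c3)oc2c1Br.[Na+].[Na+] | intermediate
6 | disodium 5,4'-bis-phenoxide of the target (not isolated) | COc1cc(-c2cc(=O)c3c([O-])c(OC)c(OC)c(OC)c3o2)cc(OC)c1[O-].[Na+].[Na+] | intermediate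
7 | 5,4'-dihydroxy-6,7,8,3',5'-pentamethoxyflavone | COc1cc(-c2cc(=O)c3c(O)c(OC)c(OC)c(OC)c3o2)cc(OC)c1O | target

Total step count: 3
Longest linear sequence: 3

Steps most likely to fail

1. Step 3.
- Risk: the exchange may stall, or give way to hydrodebromination, at one of the four sites. Closely related products that are hard to separate would then build up.
- Risk: long heating with methoxide may strip the crowded 7-O-methyl group by attack at its methyl carbon. It may also fragment a ring-opened ring C by retro-Claisen cleavage.
- Fallback, from 2 back to 7: the rings are oxygenated one at a time, so each copper step exchanges only two bromides on a substrate type with direct precedent, and the material is purified in between. Two equivalents of bromine in acetic acid at room temperature should stop at the more nucleophilic ring A and give 6,8-dibromo-5,4'-dihydroxy-7-methoxyflavone F1. Copper-catalysed methanolysis with 4 then gives 5,4'-dihydroxy-6,7,8-trimethoxyflavone (xanthomicrol) F2. With ring A fully substituted, two further equivalents of bromine go ortho to the 4'-OH and give 3',5'-dibromo-5,4'-dihydroxy-6,7,8-trimethoxyflavone F3. A second methanolysis with 4, now of a plain 2,6-dibromophenol, gives 7.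

2. Step 1.
- Risk: site selectivity between O7 and O4' may be poor and methylation may run on to the diether. This would cost material and force a separation from unreacted 1.
- Fallback, from 1 back to 2: selectivity is moved from the alkylation to a deacylation. Peracetylation (Ac2O, pyridine) gives apigenin 5,7,4'-triacetate F4. Thiophenol and imidazole in NMP remove only the most electrophilic aryl acetate, the one at O7, to give 5,4'-di-O-acetylapigenin F5. Its single free hydroxyl is methylated (MeI, K2CO3, acetone) to genkwanin 5,4'-diacetate F6. Methanolysis (K2CO3, MeOH, then dilute acid) frees both phenols and gives 2.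

3. Step 2.
- Risk: bromination may run on to C3 by addition–elimination at the pyranone double bond.
- Risk: ring B may stay partly unbrominated because half-brominated material leaves the solution.
- Fallback, from 2 back to 7: the halogen is changed, and with it the substrate of the copper step. N-Iodosuccinimide (4.2 equiv) in DMF with catalytic trifluoroacetic acid works in homogeneous solution. It is a milder electrophile that should attack only the phenol- and ether-activated carbons, giving 6,8,3',5'-tetraiodo-5,4'-dihydroxy-7-methoxyflavone F7. This tetraiodide is taken with 4 through the copper-catalysed methanolysis and acid quench of step 3, where aryl iodides should exchange at lower temperature, and gives 7.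

Further compounds
F1 | step 3 | 6,8-dibromo-5,4'-dihydroxy-7-methoxyflavone | COc1c(Br)c(O)c2c(=O)cc(-c3ccc(O)cc3)oc2c1Br
F2 | step 3 | 5,4'-dihydroxy-6,7,8-trimethoxyflavone (xanthomicrol) | COc1c(OC)c(O)c2c(=O)cc(-c3ccc(O)cc3)oc2c1OC
F3 | step 3 | 3',5'-dibromo-5,4'-dihydroxy-6,7,8-trimethoxyflavone | COc1c(OC)c(O)c2c(=O)cc(-c3cc(Br)c(O)c(Br)c3)oc2c1OC
F4 | step 1 | apigenin 5,7,4'-triacetate | CC(=O)Oc1ccc(-c2cc(=O)c3c(OC(C)=O)cc(OC(C)=O)cc3o2)cc1
F5 | step 1 | 5,4'-di-O-acetylapigenin (7-OH free) | CC(=O)Oc1ccc(-c2cc(=O)c3c(OC(C)=O)cc(O)cc3o2)cc1
F6 | step 1 | genkwanin 5,4'-diacetate | CC(=O)Oc1ccc(-c2cc(=O)c3c(OC(C)=O)cc(OC)cc3o2)cc1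
F7 | step 2 | 6,8,3',5'-tetraiodo-5,4'-dihydroxy-7-methoxyflavone | COc1c(I)c(O)c2c(=O)cc(-c3cc(I)c(O)c(I)c3)oc2c1I
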